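The readings are simulated on assumed constants, and the scatter is random.

How does X form? I take one L plus one Z to give X, and X plus a further Z to go on, so each L lost passes through X.

| setting | elm | alder | flask |
|---|---|---|---|
| L | 0.20 M | 0.20 M | 0.20 M |
| Z | 0.60 M | 0.30 M | 0.600 M |
| remark | the very flask that is asked about, followed so far | run made earlier |  |
| time |  |  | 15 min |

| run | time / min | X / % | L / % |
|---|---|---|---|
| elm | 0.500 | 39.8 | 53.4 |
| elm | 1.50 | 50.9 | 22.2 |
| elm | 3.00 | 43.1 | 8.7 |
| elm | 5.00 | 32.2 | 3.8 |
| alder | 1.50 | 42.7 | 46.9 |
| alder | 3.00 | 50.2 | 30.4 |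
| alder | 5.00 | 51.8 | 20.9 |
| alder | 6.00 | 50.3 | 19.5 |

(readings scatter by 0.5 percentage points)

- equivalents of Z to L, everything else as given, that leave most X at 15 min
- the amount of X then, in percent of the L charged
- the amount of X with the amounts as given



Does Z alter the split between the two steps? Elm holds X 50.9% at L 22.2%, and alder holds 51.8% at L 20.9% with half the Z charged. So I take both steps as first order in Z, which puts X and L on one curve.

What sets that curve? Over any stretch, the fall of X + L equals κ times the mean X times the fall of ln L. Replacing X by its mean, 47.0%, between the elm readings at 1.50 min and 3.00 min gives κ = 0.484, the selectivity factor, the rate constant of the second addition over that of the first.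

But a mean of a bowed curve is wrong, isn't it? Put it back: with l as L in fraction of the charge, X = (l^κ − l)/(1 − κ). For elm this gives 39.6% against 39.8% read, and 32.5% against 32.2%, from readings not used for κ.

And the most X? By my reckoning, 50.6% at L 24.5%, which consumes about 1.00 equivalents of Z. I hold that as a floor, because the curve does not tell how far L gets by 15 min.

The forecast gives 1.15 equiv, 51% and, as charged, 12%, with the loading “more if the decay is real”.

The flask gives 1.11 equiv, 51.0% and 12.6%.

    L + Z → X (k = 0.0404 M⁻¹ s⁻¹)
    Z + X → Q (k = 0.0192 M⁻¹ s⁻¹)
    2 Z → G (k = 0.00253 M⁻¹ s⁻¹)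

At 15 min the flask as charged holds L 0.367%, which the curve turns into X 12.1%, against 12.6% in the flask. For the forecast's 12% to be wrong, the Z charge would have to move: at 0.539 M or 0.692 M of Z, X at 15 min has moved 5 points from the flask's value. A neighbouring flask charged with 0.80 M of L, its Z and time as in the flask, has 0.750 equivalents of Z, so Z is the limiting reagent there, with Z 0% and L 41.1% left at 15 min. The curve turns that L into X 46.4%, and the neighbouring flask holds X 46.6%.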